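**Retrosynthetic overview**

1. The target is the C4 epimer (hydroxymethyl trans to the C10 methyl) and 12R allylic-transposed isomer of andrographolide. The last bond made is C12–O, by a suprafacial 1,3-oxygen shift from C14 in 4-epi-andrographolide 10 (14S, 12E → 12R), which also creates the butenolide.
2. 10 ⇐ 3-ketone 8 by axial hydride delivery; 8 ⇐ formaldehyde aldol at C4 of a C3–C4 enolate, on the face anti to the C10 methyl (this inverts C4).
3. The enolate ⇐ retro-Claisen deformylation of 3-oxo-19-al 5 ⇐ double oxidation of 14-O-TES-andrographolide 4 ⇐ andrographolide 1.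
4. Ring order: no ring is built. Rings A and B and the lactone come intact from 1; C5, C9, C10 and C14 are carried through, C3 is re-set by reduction, C4 and C12 are set in the route.

Assumption: andrographolide (bulk plant extract, sold at kilogram scale) is taken as a cheap commercial starting material. Labdane numbering is used; the hydroxymethyl carbon of the target is called C18.

**Step 1**
Reactants: 1 andrographolide
Product: 4 14-O-triethylsilylandrographolide, via andrographolide 3,19-O-phenylboronate 2 (not isolated), via 14-O-triethylsilylandrographolide 3,19-O-phenylboronate 3 (not isolated)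
Conditions: PhB(OH)2 (1.05 equiv), pyridine, 4 Å MS, rt; TESCl (1.5 equiv), DMAP (10 mol%), 0 °C → rt; then neopentyl glycol (5 equiv), MeOH, rt
Reagents that add atoms: chlorotriethylsilane (TESCl), CC[Si](Cl)(CC)CC
Why: Transient cyclic boronate masking: the 3-OH/19-OH 1,3-diol (the pair that forms the known acetonide) closes to a dioxaborinane, only the allylic 14-OH is left for silylation, and boronate transesterification then frees the diol; no stereocentre is touched.

**Step 2**
Reactants: 4 14-O-triethylsilylandrographolide
Product: 5 3,19-dioxo-14-O-triethylsilylandrographolide (3-ketone, C19 aldehyde)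
Conditions: DMP (3 equiv), pyridine (6 equiv), CH2Cl2, 0 °C → rt
Reagents that add atoms: none
Why: Dess–Martin oxidation of the secondary 3-OH and the primary 19-OH gives a β-keto aldehyde that cannot enolise between the carbonyls because C4 is quaternary, while the TES ether preserves C14 (S) and the alkylidene lactone.

**Step 3**
Reactants: 5 3,19-dioxo-14-O-triethylsilylandrographolide
Product: 8 14-O-triethylsilyl-3-oxo-4-epi-andrographolide, via lithium enolate 6 (not isolated), via lithium aldolate 7 (not isolated)
Conditions: LiOEt (1.05 equiv, 1.0 M in THF), THF, −78 → −20 °C; CH2O (gas, from cracked paraformaldehyde), −78 °C; AcOH quench at −78 °C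
Reagents that add atoms: formaldehyde, C=O
Why: Retro-Claisen (deacylative) enolate release followed by aldol addition: ethoxide adds to the axial C19 aldehyde and expels ethyl formate to give only the C3–C4 enolate, which takes up monomeric formaldehyde on the face anti to the axial C10 methyl (the sense known from reductive hydroxymethylation of 4-methyl-3-keto decalins), setting C4 as S with the hydroxymethyl equatorial.

**Step 4**
Reactants: 8 14-O-triethylsilyl-3-oxo-4-epi-andrographolide
Product: 10 4-epi-andrographolide, via 14-O-triethylsilyl-4-epi-andrographolide 9 (not isolated)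
Conditions: NaBH4, CeCl3·7H2O, MeOH, −40 °C; then 1 M aq HCl to pH 2, 0 °C → rt
Reagents that add atoms: none
Why: Luche reduction: hydride attacks the C3 ketone axially, away from the axial C4 methyl (as in 4-hydroxymethyl-4-methyl-3-keto terpenoids), giving the equatorial 3R alcohol 1,2-selectively beside the enoate, and dilute acid then hydrolyses the secondary TES ether on the acid-tolerant andrographolide core.

**Step 5**
Reactants: 10 4-epi-andrographolide
Product: 11 (12R)-14-deoxy-12-hydroxy-4-epi-andrographolide (target)
Conditions: Ph3SiOReO3 (5 mol%), 2,6-di-tert-butyl-4-methylpyridine (10 mol%), THF/CH2Cl2 (1:1), 0 °C → rt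
Reagents that add atoms: none
Why: Proposed new method: Ph3SiOReO3 exchanges onto the allylic 14-OH to give a perrhenate ester whose oxo ligand is delivered to C12 through a six-membered chair-like [3,3] shift on the same face that O14 leaves, so the fixed 12E geometry and the 14S centre translate into 12R while the more stable endocyclic butenolide (relief of allylic strain) drives the equilibrium; the closest known reaction type is the oxorhenium-catalysed 1,3-transposition of simple allylic alcohols, not shown on an α-alkylidene-β-hydroxy-γ-butyrolactone or used to relay a ring stereocentre to an exocyclic carbinol.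

**Compound list**

1 | andrographolide (3R,4R,5S,9R,10S,14S,12E) | C=C1CC[C@@H]2[C@](C)(CO)[C@H](O)CC[C@@]2(C)[C@@H]1C/C=C1/C(=O)OC[C@H]1O | starting material
2 | andrographolide 3,19-O-phenylboronate (cyclic dioxaborinane over O3 and O19) | C=C1CC[C@@H]2[C@]3(C)COB(c4ccccc4)O[C@@H]3CC[C@@]2(C)[C@@H]1C/C=C1/C(=O)OC[C@H]1O | intermediate
3 | 14-O-triethylsilylandrographolide 3,19-O-phenylboronate | C=C1CC[C@@H]2[C@]3(C)COB(c4ccccc4)O[C@@H]3CC[C@@]2(C)[C@@H]1C/C=C1/C(=O)OC[C@H]1O[Si](CC)(CC)CC | intermediate
4 | 14-O-triethylsilylandrographolide | C=C1CC[C@@H]2[C@](C)(CO)[C@H](O)CC[C@@]2(C)[C@@H]1C/C=C1/C(=O)OC[C@H]1O[Si](CC)(CC)CC | intermediate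
5 | 3,19-dioxo-14-O-triethylsilylandrographolide (3-ketone, axial C19 aldehyde, 4R) | C=C1CC[C@@H]2[C@](C)(C=O)C(=O)CC[C@@]2(C)[C@@H]1C/C=C1/C(=O)OC[C@H]1O[Si](CC)(CC)CC | intermediate
6 | lithium enolate (19-nor C3–C4 lithium enolate, O14 TES) | C=C1CC[C@@H]2C(C)=C(O[Li])CC[C@@]2(C)[C@@H]1C/C=C1/C(=O)OC[C@H]1O[Si](CC)(CC)CC | intermediate
7 | lithium aldolate (lithium C18 alkoxide of 8) | C=C1CC[C@@H]2[C@@](C)(CO[Li])C(=O)CC[C@@]2(C)[C@@H]1C/C=C1/C(=O)OC[C@H]1O[Si](CC)(CC)CC | intermediate
8 | 14-O-triethylsilyl-3-oxo-4-epi-andrographolide (4S, hydroxymethyl trans to the C10 methyl) | C=C1CC[C@@H]2[C@@](C)(CO)C(=O)CC[C@@]2(C)[C@@H]1C/C=C1/C(=O)OC[C@H]1O[Si](CC)(CC)CC | intermediate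
9 | 14-O-triethylsilyl-4-epi-andrographolide (3R,4S) | C=C1CC[C@@H]2[C@@](C)(CO)[C@H](O)CC[C@@]2(C)[C@@H]1C/C=C1/C(=O)OC[C@H]1O[Si](CC)(CC)CC | intermediate
10 | 4-epi-andrographolide (3R,4S,5S,9R,10S,14S,12E) | C=C1CC[C@@H]2[C@@](C)(CO)[C@H](O)CC[C@@]2(C)[C@@H]1C/C=C1/C(=O)OC[C@H]1O | intermediate
11 | (12R)-14-deoxy-12-hydroxy-4-epi-andrographolide (3R,4S,5S,9R,10S,12R) | C=C1CC[C@@H]2[C@@](C)(CO)[C@H](O)CC[C@@]2(C)[C@@H]1C[C@@H](O)C1=CCOC1=O | target

**Totals**

Total steps: 5. Longest linear sequence: 5.

**Steps most likely to fail**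

Step 5 (the proposed new step). The electron-poor allyl unit may turn over slowly, and elimination to the 11,12-diene or acid-triggered ether formation between O12 and C8 could compete. The fallback uses known chemistry, sets out from 10 and comes back at 11. Peracetylation (Ac2O, pyridine, rt) gives 3,14,18-tri-O-acetyl-4-epi-andrographolide F3. PdCl2(MeCN)2 (5 mol%) in THF at rt then effects the [3,3] shift of the allylic acetate under divalent palladium catalysis (cyclisation-induced rearrangement, suprafacial) to give (12R)-3,12,18-tri-O-acetyl-14-deoxy-12-hydroxy-4-epi-andrographolide F4. K2CO3 (catalytic) in MeOH at 0 °C removes the three acetates to give 11.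

Step 3. Ethoxide or the enolate may attack the alkylidene lactone, proton transfer may scramble the enolate, and the lithium aldolate may revert. The fallback sets out from 5 and comes back at 8. The same deformylation is quenched with TMSCl/Et3N at −78 °C to isolate the 19-nor C3–C4 trimethylsilyl enol ether F2. A Mukaiyama hydroxymethylation with aqueous formaldehyde and Yb(OTf)3 (10 mol%) in THF at rt then forms the C4–C18 bond under neutral Lewis-acid catalysis, so that no free enolate or aldolate coexists with the lactone.

Step 1. Boronate masking or its removal may be incomplete and give mixed silyl ethers. The fallback sets out from 1 and comes back at 5, replacing steps 1 and 2. TESCl (2.2 equiv) with imidazole in DMF at −20 °C silylates the primary 19-OH and the allylic 14-OH but not the neopentyl 3-OH, giving 14,19-bis-O-triethylsilylandrographolide F1. Swern oxidation ((COCl)2, DMSO, CH2Cl2, −78 → −30 °C; Et3N) then oxidises the free 3-OH and converts the primary TES ether directly into the aldehyde, while the secondary 14-O-TES ether survives, giving 5.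

**Further compounds**

F1 | step 1 | 14,19-bis-O-triethylsilylandrographolide | C=C1CC[C@@H]2[C@](C)(CO[Si](CC)(CC)CC)[C@H](O)CC[C@@]2(C)[C@@H]1C/C=C1/C(=O)OC[C@H]1O[Si](CC)(CC)CC
F2 | step 3 | 19-nor C3–C4 trimethylsilyl enol ether of 14-O-triethylsilylandrographolide | C=C1CC[C@@H]2C(C)=C(O[Si](C)(C)C)CC[C@@]2(C)[C@@H]1C/C=C1/C(=O)OC[C@H]1O[Si](CC)(CC)CC
F3 | step 5 | 3,14,18-tri-O-acetyl-4-epi-andrographolide | C=C1CC[C@@H]2[C@@](C)(COC(C)=O)[C@H](OC(C)=O)CC[C@@]2(C)[C@@H]1C/C=C1/C(=O)OC[C@H]1OC(C)=O
F4 | step 5 | (12R)-3,12,18-tri-O-acetyl-14-deoxy-12-hydroxy-4-epi-andrographolide | C=C1CC[C@@H]2[C@@](C)(COC(C)=O)[C@H](OC(C)=O)CC[C@@]2(C)[C@@H]1C[C@@H](OC(C)=O)C1=CCOC1=O
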